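The target is cut at its pyran ring: O1–C8a, C4–C4a and O1–C2 are all made in one operation from an aryne and 3-methylbut-2-enal. The ring is fused at C4a–C8a with C4 beside the aroyl-bearing C5 and O1 on the far carbon, which is the sense in which a 3-aroyl aryne accepts carbonyl oxygen (remote carbon) and carbonyl carbon (near carbon); formal [2+2] addition, benzoxete opening and oxa-6π closure then deliver the 2,2-dimethyl-2H-chromene. The precursor is the full benzophenone as an ortho-silylaryl triflate, silicon between triflate and ketone, the future C7 oxygen as an isopropyl ether and ring A as its trimethyl ether.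

Key step: step 8

Remark on the chemistry: the structures of aryne precursor 15 and chromene 20 are consistent with the target and are used as drawn; silicon is placed by bromine–lithium exchange and O→C silyl shift on an acetal-protected aldehyde, and the ketone is made afterwards, because ortho-lithiation of a 3-carbamoyloxy-5-alkoxybenzophenone would favour the site between the two oxygens and would expose the ketone and the acidic ring A positions to alkyllithium.

Step 1
Reactants: 1 3,5-dimethoxybenzaldehyde
Product: 2 2-bromo-3,5-dimethoxybenzaldehyde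
Conditions: NBS (1.05 equiv), MeCN, 0 °C → rt
Reagents that add atoms: N-bromosuccinimide, O=C1CCC(=O)N1Br
Why: Electrophilic aromatic bromination should go to C2, which is para to one methoxy group and ortho to the other, and not to the site between them, so the bromine marks the carbon that will later carry silicon.

Step 2
Reactants: 2 2-bromo-3,5-dimethoxybenzaldehyde
Product: 3 2-bromo-3,5-dihydroxybenzaldehyde
Conditions: BBr3 (4 equiv), CH2Cl2, −78 °C → rt; then H2O, 0 °C
Reagents that add atoms: none
Why: Lewis-acid cleavage of aryl methyl ethers with BBr3 should free both phenols, the aldehyde being only reversibly complexed and the aryl bromide inert.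

Step 3
Reactants: 3 2-bromo-3,5-dihydroxybenzaldehyde
Product: 4 2-bromo-5-(dimethoxymethyl)benzene-1,3-diol
Conditions: HC(OMe)3, MeOH, TsOH·H2O (cat.), rt; Et3N quench
Reagents that add atoms: trimethyl orthoformate, COC(OC)OC; methanol, CO
Why: Acid-catalysed acetalisation, driven by the orthoformate as water scavenger and tolerant of free phenols in methanol, should mask the aldehyde, the one group that would not survive butyllithium in step 4.

Step 4
Reactants: 4 2-bromo-5-(dimethoxymethyl)benzene-1,3-diol
Product: 9 3-formyl-5-hydroxy-2-(trimethylsilyl)phenyl trifluoromethanesulfonate, via bis(trimethylsilyl) ether 5 (not isolated), via aryllithium 6 (not isolated), via lithium phenoxide 7 (not isolated), via silyl ether triflate 8 (not isolated)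
Conditions: HMDS, THF, 65 °C, then evaporation; n-BuLi (1.05 equiv), THF, −100 → −80 °C; Tf2O (1.1 equiv), −100 → −78 °C; then 1 M HCl, THF, 0 °C
Reagents that add atoms: hexamethyldisilazane, C[Si](C)(C)N[Si](C)(C)C; trifluoromethanesulfonic anhydride, O=S(=O)(OS(=O)(=O)C(F)(F)F)C(F)(F)F; water, O
Why: In this retro-Brook route to ortho-silylaryl triflates, bromine–lithium exchange at C2 should be followed by 1,3 O→C silyl shift from the only neighbouring silyl ether, so the single phenoxide that is triflated is the one next to silicon while the remote oxygen stays a silyl ether until dilute acid hydrolyses it together with the acetal.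

Step 5
Reactants: 9 3-formyl-5-hydroxy-2-(trimethylsilyl)phenyl trifluoromethanesulfonate
Product: 10 3-formyl-5-isopropoxy-2-(trimethylsilyl)phenyl trifluoromethanesulfonate
Conditions: i-PrOH, PPh3, DIAD, THF, 0 °C → rt
Reagents that add atoms: propan-2-ol, CC(C)O
Why: Mitsunobu etherification of the acidic, unhindered phenol should proceed under neutral conditions, so that neither base nor fluoride meets the silyl triflate.

Step 6
Reactants: 10 3-formyl-5-isopropoxy-2-(trimethylsilyl)phenyl trifluoromethanesulfonate; 11 1,3,5-trimethoxybenzene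
Product: 14 3-[hydroxy(2,4,6-trimethoxyphenyl)methyl]-5-isopropoxy-2-(trimethylsilyl)phenyl trifluoromethanesulfonate (racemic), via 2,4,6-trimethoxyphenyllithium 12 (not isolated), via 2,4,6-trimethoxyphenylmagnesium bromide 13 (not isolated)
Conditions: 11 (1.3 equiv), n-BuLi (1.2 equiv), THF, 0 °C → rt; MgBr2·OEt2, −78 → 0 °C; then 10, THF, −78 → −40 °C; sat. NH4Cl at −40 °C
Reagents that add atoms: none
Why: Lithiation of 11 between two methoxy groups, transmetalation to magnesium and Grignard addition to the aldehyde should give the diaryl carbinol as a racemate (its stereocentre is erased in step 7), the magnesium reagent and the magnesium alkoxide being too weakly nucleophilic in the cold to attack sulfur or silicon of the silyl triflate.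

Step 7
Reactants: 14 3-[hydroxy(2,4,6-trimethoxyphenyl)methyl]-5-isopropoxy-2-(trimethylsilyl)phenyl trifluoromethanesulfonate
Product: 15 5-isopropoxy-3-(2,4,6-trimethoxybenzoyl)-2-(trimethylsilyl)phenyl trifluoromethanesulfonate
Conditions: Dess–Martin periodinane, NaHCO3, CH2Cl2, 0 °C → rt
Reagents that add atoms: none
Why: Dess–Martin oxidation of the doubly benzylic secondary alcohol under buffered, non-nucleophilic conditions should give the diaryl ketone without touching the C–Si or O–Tf bond and without ionising the acid-sensitive carbinol.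

Step 8
Reactants: 15 5-isopropoxy-3-(2,4,6-trimethoxybenzoyl)-2-(trimethylsilyl)phenyl trifluoromethanesulfonate; 16 3-methylbut-2-enal
Product: 20 (7-isopropoxy-2,2-dimethyl-2H-chromen-5-yl)(2,4,6-trimethoxyphenyl)methanone, via aryne 17 (not isolated), via benzoxete 18 (not isolated), via ortho-quinone methide 19 (not isolated)
Conditions: 16 (5 equiv), CsF (3 equiv), MeCN, rt → 40 °C, slow addition of 15
Reagents that add atoms: none
Why: Fluoride attacks silicon and triflate leaves to give aryne 17; the aldehyde oxygen of 16 adds to the aryne carbon remote from the aroyl group (future C8a) and the aryl anion formed beside the aroyl group (future C4a) collapses onto the carbonyl carbon, so benzoxete 18 holds O1–C8a and C4–C4a. Thermal 4π opening of the strained oxete gives ortho-quinone methide 19, whose 1-oxatriene closes the six-membered pyran by thermal disrotatory 6π electrocyclisation (O1–C2) and restores the aromaticity of ring B. This is the known chromene synthesis from arynes and α,β-unsaturated aldehydes, an extension of the formal [2+2] insertion of arynes into C=O bonds. No stereocentre results, since C2 carries two methyl groups and the benzoxete carbon becomes sp2 on ring opening. The regiochemistry (oxygen to C8a, carbon to C4a) should be secured by the σ-withdrawing aroyl group, which polarises the aryne, stabilises the adjacent aryl anion and shields C4a with its twisted, doubly ortho-substituted ring, while the C7 isopropoxy group is the least σ-withdrawing oxygen substituent and so the weakest opposing influence. The aryne must also choose the aldehyde over its own hindered diaryl ketone and over ene or self-addition paths, which excess enal and slow release from sparingly soluble CsF should ensure.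

Step 9
Reactants: 20 (7-isopropoxy-2,2-dimethyl-2H-chromen-5-yl)(2,4,6-trimethoxyphenyl)methanone
Product: 21 (2-hydroxy-4,6-dimethoxyphenyl)(7-hydroxy-2,2-dimethyl-2H-chromen-5-yl)methanone
Conditions: BCl3 (4 equiv, 1 M in CH2Cl2), CH2Cl2, −78 → 0 °C; then MeOH, aq. NaHCO3
Reagents that add atoms: none
Why: In this Lewis-acid ether cleavage, BCl3 bound to the ketone oxygen should remove one flanking methyl group of ring A through a six-membered chelate and then stop because the aryloxyboron chelate blocks the carbonyl, while free BCl3 ionises the secondary isopropyl ether at C7; the para methyl ether is unactivated and the pyran should be tolerated at or below 0 °C, as in chelation-controlled demethylations of other 2,2-dimethylchromenyl ketones.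

Compound list
1 | 3,5-dimethoxybenzaldehyde | COc1cc(OC)cc(C=O)c1 | starting material
2 | 2-bromo-3,5-dimethoxybenzaldehyde | COc1cc(OC)c(Br)c(C=O)c1 | intermediate
3 | 2-bromo-3,5-dihydroxybenzaldehyde | O=Cc1cc(O)cc(O)c1Br | intermediate
4 | 2-bromo-5-(dimethoxymethyl)benzene-1,3-diol | COC(OC)c1cc(O)cc(O)c1Br | intermediate
5 | 2-bromo-1-(dimethoxymethyl)-3,5-bis(trimethylsilyloxy)benzene | COC(OC)c1cc(O[Si](C)(C)C)cc(O[Si](C)(C)C)c1Br | intermediate (not isolated)
6 | [2-(dimethoxymethyl)-4,6-bis(trimethylsilyloxy)phenyl]lithium | COC(OC)c1cc(O[Si](C)(C)C)cc(O[Si](C)(C)C)c1[Li] | intermediate (not isolated)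
7 | lithium 3-(dimethoxymethyl)-2-(trimethylsilyl)-5-(trimethylsilyloxy)phenoxide | COC(OC)c1cc(O[Si](C)(C)C)cc([O-])c1[Si](C)(C)C.[Li+] | intermediate (not isolated)
8 | 3-(dimethoxymethyl)-2-(trimethylsilyl)-5-(trimethylsilyloxy)phenyl trifluoromethanesulfonate | COC(OC)c1cc(O[Si](C)(C)C)cc(OS(=O)(=O)C(F)(F)F)c1[Si](C)(C)C | intermediate (not isolated)
9 | 3-formyl-5-hydroxy-2-(trimethylsilyl)phenyl trifluoromethanesulfonate | O=Cc1cc(O)cc(OS(=O)(=O)C(F)(F)F)c1[Si](C)(C)C | intermediate
10 | 3-formyl-5-isopropoxy-2-(trimethylsilyl)phenyl trifluoromethanesulfonate | CC(C)Oc1cc(C=O)c([Si](C)(C)C)c(OS(=O)(=O)C(F)(F)F)c1 | intermediate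
11 | 1,3,5-trimethoxybenzene | COc1cc(OC)cc(OC)c1 | starting material
12 | 2,4,6-trimethoxyphenyllithium | [Li]c1c(OC)cc(OC)cc1OC | intermediate (not isolated)
13 | 2,4,6-trimethoxyphenylmagnesium bromide | COc1cc(OC)c([Mg]Br)c(OC)c1 | intermediate (not isolated)
14 | 3-[hydroxy(2,4,6-trimethoxyphenyl)methyl]-5-isopropoxy-2-(trimethylsilyl)phenyl trifluoromethanesulfonate, racemic | COc1cc(OC)c(C(O)c2cc(OC(C)C)cc(OS(=O)(=O)C(F)(F)F)c2[Si](C)(C)C)c(OC)c1 | intermediate
15 | 5-isopropoxy-3-(2,4,6-trimethoxybenzoyl)-2-(trimethylsilyl)phenyl trifluoromethanesulfonate | COc1cc(OC)c(C(=O)c2cc(OC(C)C)cc(OS(=O)(=O)C(F)(F)F)c2[Si](C)(C)C)c(OC)c1 | intermediate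
16 | 3-methylbut-2-enal | CC(C)=CC=O | starting material
17 | (5-isopropoxy-1,2-didehydrobenzen-3-yl)(2,4,6-trimethoxyphenyl)methanone (aryne) | COc1cc(OC)c(C(=O)C2=CC(OC(C)C)=CC#C2)c(OC)c1 | intermediate (not isolated)
18 | [5-isopropoxy-2-(2-methylprop-1-en-1-yl)-2H-benzo[b]oxet-3-yl](2,4,6-trimethoxyphenyl)methanone, racemic | COc1cc(OC)c(C(=O)c2cc(OC(C)C)cc3c2C(C=C(C)C)O3)c(OC)c1 | intermediate (not isolated)
19 | (6Z)-3-isopropoxy-6-(3-methylbut-2-en-1-ylidene)-5-(2,4,6-trimethoxybenzoyl)cyclohexa-2,4-dien-1-one | CC(C)=C\C=C1/C(=O)C=C(OC(C)C)C=C1C(=O)c1c(OC)cc(OC)cc1OC | intermediate (not isolated)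
20 | (7-isopropoxy-2,2-dimethyl-2H-chromen-5-yl)(2,4,6-trimethoxyphenyl)methanone | COc1cc(OC)c(C(=O)c2cc(OC(C)C)cc3c2C=CC(C)(C)O3)c(OC)c1 | intermediate
21 | (2-hydroxy-4,6-dimethoxyphenyl)(7-hydroxy-2,2-dimethyl-2H-chromen-5-yl)methanone | COc1cc(O)c(C(=O)c2cc(O)cc3c2C=CC(C)(C)O3)c(OC)c1 | target

Total step count: 9. Longest linear sequence: 9 steps (1 → 21); 11 enters in step 6 after metalation in the flask.

Steps most likely to fail

Step 8. The carbonyl oxygen may add to the aryne carbon beside the aroyl group, or the aryne may be lost to protonation and self-addition before it meets the enal, so regiocontrol and mass balance could both suffer. The fallback sets out from 10 and returns at 20, with carbon and oxygen fixed by the former C–Si and C–OTf positions. Ipso-iododesilylation of 10 (ICl, CH2Cl2, 0 °C) should give 3-formyl-2-iodo-5-isopropoxyphenyl trifluoromethanesulfonate F1. An iodide-selective Heck reaction with 2-methylbut-3-en-2-ol under ligand-free phase-transfer conditions (Pd(OAc)2, n-Bu4NCl, NaHCO3, DMF, 60 °C) should give 3-formyl-2-[(E)-3-hydroxy-3-methylbut-1-en-1-yl]-5-isopropoxyphenyl trifluoromethanesulfonate F2. Triflate hydrolysis (Et4NOH, dioxane, rt) should give 3-hydroxy-2-[(E)-3-hydroxy-3-methylbut-1-en-1-yl]-5-isopropoxybenzaldehyde F3. Acid-catalysed cyclodehydration through the allyl cation (PPTS, toluene, 80 °C) should close the pyran to 7-isopropoxy-2,2-dimethyl-2H-chromene-5-carbaldehyde F4. Addition of 13 (THF, −78 °C) should give (7-isopropoxy-2,2-dimethyl-2H-chromen-5-yl)(2,4,6-trimethoxyphenyl)methanol F5, and MnO2 (CH2Cl2, rt) should oxidise it to 20.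

Step 4. Butyllithium may also cleave the remote O–Si bond, or the silyl shift may be incomplete, so that triflic anhydride meets more than one phenoxide and the differentiation of the two oxygens is lost; the acid finish could also cost the aryl–silicon bond while the para oxygen is a free phenol. The fallback sets out from 4 and returns at 10. The sequence is stopped after the silyl shift with aqueous NH4Cl, which should give 5-(dimethoxymethyl)-4-(trimethylsilyl)benzene-1,3-diol F6. The two hydroxyls are then told apart by size: Mitsunobu reaction with propan-2-ol (PPh3, DIAD, THF, 0 °C) should take the unhindered one and give 3-(dimethoxymethyl)-5-isopropoxy-2-(trimethylsilyl)phenol F7. The hindered phenol is triflated under amine base (Tf2O, pyridine, CH2Cl2, 0 °C) to 3-(dimethoxymethyl)-5-isopropoxy-2-(trimethylsilyl)phenyl trifluoromethanesulfonate F8, and buffered acetal hydrolysis (PPTS, acetone/H2O, rt) should give 10.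

Step 6. The magnesium alkoxide sits four atoms from silicon and could trigger carbon-to-oxygen silyl transfer with loss of triflate (premature aryne formation), or the doubly ortho-substituted nucleophile could attack sulfur or fail to add to the hindered aldehyde. The fallback sets out from 10 and returns at 15, so step 7 is skipped and no alkoxide is formed next to silicon. Pinnick oxidation (NaClO2, NaH2PO4, 2-methylbut-2-ene, t-BuOH/H2O) should give 5-isopropoxy-3-{[(trifluoromethyl)sulfonyl]oxy}-2-(trimethylsilyl)benzoic acid F9. Oxalyl chloride with catalytic DMF (CH2Cl2, 0 °C → rt) should give 3-(chlorocarbonyl)-5-isopropoxy-2-(trimethylsilyl)phenyl trifluoromethanesulfonate F10. Friedel–Crafts acylation of 11 (SnCl4, CH2Cl2, −40 → 0 °C) should then give 15, since 11 is among the most nucleophilic arenes and the silicon-bearing ring is deactivated toward ipso attack by its two flanking acceptors.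

Further compounds
F1 | step 8 | 3-formyl-2-iodo-5-isopropoxyphenyl trifluoromethanesulfonate | CC(C)Oc1cc(C=O)c(I)c(OS(=O)(=O)C(F)(F)F)c1
F2 | step 8 | 3-formyl-2-[(E)-3-hydroxy-3-methylbut-1-en-1-yl]-5-isopropoxyphenyl trifluoromethanesulfonate | CC(C)Oc1cc(C=O)c(/C=C/C(C)(C)O)c(OS(=O)(=O)C(F)(F)F)c1
F3 | step 8 | 3-hydroxy-2-[(E)-3-hydroxy-3-methylbut-1-en-1-yl]-5-isopropoxybenzaldehyde | CC(C)Oc1cc(O)c(/C=C/C(C)(C)O)c(C=O)c1
F4 | step 8 | 7-isopropoxy-2,2-dimethyl-2H-chromene-5-carbaldehyde | CC(C)Oc1cc(C=O)c2C=CC(C)(C)Oc2c1
F5 | step 8 | (7-isopropoxy-2,2-dimethyl-2H-chromen-5-yl)(2,4,6-trimethoxyphenyl)methanol, racemic | COc1cc(OC)c(C(O)c2cc(OC(C)C)cc3c2C=CC(C)(C)O3)c(OC)c1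
F6 | step 4 | 5-(dimethoxymethyl)-4-(trimethylsilyl)benzene-1,3-diol | COC(OC)c1cc(O)cc(O)c1[Si](C)(C)C
F7 | step 4 | 3-(dimethoxymethyl)-5-isopropoxy-2-(trimethylsilyl)phenol | COC(OC)c1cc(OC(C)C)cc(O)c1[Si](C)(C)C
F8 | step 4 | 3-(dimethoxymethyl)-5-isopropoxy-2-(trimethylsilyl)phenyl trifluoromethanesulfonate | COC(OC)c1cc(OC(C)C)cc(OS(=O)(=O)C(F)(F)F)c1[Si](C)(C)C
F9 | step 6 | 5-isopropoxy-3-{[(trifluoromethyl)sulfonyl]oxy}-2-(trimethylsilyl)benzoic acid | CC(C)Oc1cc(C(=O)O)c([Si](C)(C)C)c(OS(=O)(=O)C(F)(F)F)c1
F10 | step 6 | 3-(chlorocarbonyl)-5-isopropoxy-2-(trimethylsilyl)phenyl trifluoromethanesulfonate | CC(C)Oc1cc(C(=O)Cl)c([Si](C)(C)C)c(OS(=O)(=O)C(F)(F)F)c1
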